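The earlier runs and the new flask stem from a simulated flask from invented constants.

- A small charge of L is worth the E it returns, so the scale for this plate has its zero at a return of 1: each L charged ends as one E.

| flask | G | L | J | remark | time |
|---|---|---|---|---|---|
| ash | 1 M | 0.89 M | 0.80 M | run made earlier |  |
| alder | 1 M | 1.4 M | 0.80 M | run made earlier |  |
| midnight | 1.0 M | 1.00 M | 0.800 M |  | 20 min |
| autumn | 1.0 M | 0.600 M | 0.800 M |  | 60 min |

| run | time / min | E / % | G / % |
|---|---|---|---|
| ash | 0.833 | 32.3 | 39.5 |
| ash | 1.33 | 39.2 | 29.3 |
| ash | 2.00 | 45.7 | 24.9 |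
| ash | 3.00 | 52.0 | 22.3 |
| ash | 4.00 | 56.7 | 20.9 |
| ash | 6.00 | 62.4 | 20.6 |
| ash | 10.0 | 67.8 | 20.7 |
| alder | 0.833 | 41.7 | 23.6 |
| alder | 1.33 | 49.0 | 18.1 |
| alder | 2.00 | 56.2 | 14.4 |
| alder | 3.00 | 64.0 | 13.0 |
| alder | 4.00 | 69.8 | 11.4 |
| alder | 6.00 | 77.0 | 8.8 |
| alder | 10.0 | 83.5 | 6.2 |

(each reading ± 0.3 percentage points)

1. the winner by amount of E, in percent of the G charged; "neither" if no more than 2 percentage points parts them (midnight / autumn / neither)
2. how much E is there at the end, in percent of the G charged: midnight
3. how much E is there at the end, in percent of the G charged: autumn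

- a reading of G is of its free form alone

- Ash holds less L than G, so its E can price L.
- In ash, E gains 17 percentage points from 2.00 min to 6.00 min, then 5.4 points by 10.0 min.
- If equal later windows keep shrinking by that ratio, 2.6 points remains, and ash ends near 70.4%.
- Per L charged, that is a return on L of 0.791, meaning moles of E at the end per mole of L charged, a reading with the scatter of the runs.
- This reply's own reckoning multiplies that return by the charge of L: midnight 79.1%, autumn 47.4%. Midnight leads by more than the margin.
- The forecast says midnight, with 79% and 57%, on the ground that “an hour nearly exhausts L”. Its autumn number lies close to L wholly turned into E, 60.0%, and above this reckoning.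
- The flasks give midnight as winner, with midnight at 76.3% and autumn at 51.2%, which is 5.8 points under the forecast.

    J + X → D (k = 0.380 M⁻¹ s⁻¹)
    L → Q (k = 0.00130 s⁻¹)
    G + L → E + X (k = 0.0150 M⁻¹ s⁻¹)
    G + X ⇌ Z, settled at all times (K = 160 M⁻¹)

- The difference in charge of L is the main reason that autumn ends with less E than midnight: with that difference taken away, autumn gives 76.8% instead of 51.2%. Autumn's return is 0.853, short of 1, with L, its limiting reagent, at 0% of its charge. The passing of L into Q is part of the reason: the same autumn flask without that step gives 60.0% instead of 51.2%.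
- In a neighbour of autumn charged with 0.15 M of L, the return of 0.791 gives 11.9% of E; the computed flask gives 13.6%.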